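**Retrosynthetic overview**

1. The pyridone ring is closed last: N1–C2 by condensation of an O-methyl oxime nitrogen with a methyl ketone, C2–C3 and C4–C4a by two acylations of that oxime ether.
2. C8–OMe comes from cis-selective hydride reduction of a 2-(methoxyimino)cyclohexanone and O-methylation; the nitrogen on C8a comes from nitrosation of a regiodefined enolate.
3. That enolate comes from (S)-4-octylcyclohex-2-enone, made by one-carbon ring expansion of a five-membered ring (iron-mediated opening of a siloxycyclopropane). This is the key step: it puts the carbonyl (C8) opposite the octyl centre and marks C8a and C4a.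
4. The C5 stereocentre comes from copper-catalysed asymmetric conjugate addition of octyl (from oct-1-ene) to cyclopent-2-enone, with silyl trapping and cyclopropanation in the same flask.
5. Ring order: cyclopentane (bought), cyclopropane (temporary), cyclohexane by ring expansion, pyridone.

Assumption: the target is the (5S,8R) isomer as written (octyl and 8-methoxy cis), and the phosphoramidite antipode that gives the S adduct in step 1 is used.

**Route**

Step 1
Reactants: 1 cyclopent-2-en-1-one; 2 oct-1-ene
Product: 5 (1S,4S,5R)-4-octyl-1-(trimethylsilyloxy)bicyclo[3.1.0]hexane, via octylzirconocene chloride 3 (not isolated), via silyl enol ether 4 (not isolated)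
Conditions: 2, Cp2ZrHCl, CH2Cl2, rt; then 1, CuCl (10 mol%), AgNTf2 (11 mol%), chiral phosphoramidite ligand (10 mol%), Me3SiCl, Et2O, rt; then Et2Zn, CH2I2, 0 °C to rt
Reagents that add atoms: chlorotrimethylsilane, C[Si](C)(C)Cl; diiodomethane, ICI
Why: Hydrozirconation of 2 and copper-catalysed asymmetric conjugate addition of the alkylzirconium to 1 set the octyl-bearing centre as S by ligand control, the enolate is silylated with its C=C fixed on the side of the new centre, and Furukawa–Simmons–Smith cyclopropanation of this electron-rich alkene goes anti to the octyl group.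

Step 2
Reactants: 5
Product: 7 (S)-4-octylcyclohex-2-en-1-one, via chloroketone 6 (not isolated)
Conditions: FeCl3, DMF, 0 °C to rt; then NaOAc, MeOH, reflux
Reagents that add atoms: none
Why: Ito–Saegusa ring expansion, in which trivalent iron oxidises the siloxycyclopropane, the ring-fusion bond breaks to the secondary β-keto radical of the six-membered ring, and chlorine transfer followed by E1cB loss of HCl gives the enone; the stereocentre is untouched and the C=C records which α-carbon is the inserted one (later C8a).

Step 3
Reactants: 7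
Product: 10 (2E,4S)-2-(methoxyimino)-4-octylcyclohexan-1-one, via lithium enolate 8 (not isolated), via lithium oximate 9 (not isolated)
Conditions: LiBH(s-Bu)3 (L-Selectride), THF, −78 °C; then isoamyl nitrite, −78 to 0 °C; then MeI, DMPU, rt
Reagents that add atoms: isoamyl nitrite, CC(C)CCON=O; iodomethane, CI
Why: Conjugate reduction gives only the enolate on the inserted carbon, C-nitrosation of that enolate (α-oximation by an alkyl nitrite) and O-alkylation of the oximate put the N–OMe unit on the future C8a; no stereocentre is formed and the E oxime ether (methoxy away from the carbonyl) is expected.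

Step 4
Reactants: 10
Product: 11 (1R,2E,4S)-2-(methoxyimino)-4-octylcyclohexan-1-ol
Conditions: LiBH(s-Bu)3 (L-Selectride), THF, −78 °C; then H2O
Reagents that add atoms: none
Why: Bulky-hydride reduction of a 4-alkylcyclohexanone goes by equatorial attack to the axial alcohol, cis to the equatorial octyl group (the 4-tert-butylcyclohexanone pattern), which sets the carbinol centre as R; the oxime ether is not reduced by borohydrides.

Step 5
Reactants: 11
Product: 12 (1E,2R,5S)-2-methoxy-5-octylcyclohexan-1-one O-methyl oxime
Conditions: NaH, MeI, THF, 0 °C to rt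
Reagents that add atoms: iodomethane, CI
Why: Williamson etherification of the secondary alkoxide with retention, since the C–O bond is not broken; the oxime ether offers no site acidic enough for NaH.

Step 6
Reactants: 12; 13 methyl 2-methoxyacetate
Product: 15 2-methoxy-1-[(1R,2E,3R,6S)-3-methoxy-2-(methoxyimino)-6-octylcyclohexyl]ethan-1-one, via lithium azaenolate 14 (not isolated)
Conditions: LiN(CHMe2)2 (LDA), THF, −78 °C; then 13, −78 to 0 °C; then AcOH
Reagents that add atoms: none
Why: syn-Directed α-lithiation of the O-methyl oxime takes place at the CH2 that faces the N-methoxy group (the other α-carbon is tertiary and anti), and Claisen-type C-acylation of the azaenolate by the ester forms the C4a–C4 bond; the new centre is enolisable (trans isomer drawn) and becomes sp2 in step 7.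

Step 7
Reactants: 15; 16 N-methoxy-N-methylacetamide
Product: 19 (5S,8R)-1,3,8-trimethoxy-2-methyl-5-octyl-5,6,7,8-tetrahydroquinolin-4(1H)-one, via dilithium dianion 17 (not isolated), via enolised diketone 18 (not isolated)
Conditions: LiN(CHMe2)2 (LDA, 2.2 equiv), THF, −78 to −20 °C; then 16, −78 to 0 °C; then AcOH, 60 °C
Reagents that add atoms: none
Why: Proposed new method: a one-flask pyridone annulation of a β-keto O-methyl oxime, in which double deprotonation (first the doubly activated ring C–H, then the methoxymethylene) gives a dianion that the Weinreb amide acetylates at its terminal carbon as in the Hauser γ-acylation of β-diketone dianions, and on acidification the oxime ether, through its N-methoxy enamine tautomer, adds its nitrogen to the new methyl ketone and loses water to give the 1-methoxy-4-pyridone; the closest known reaction type is the condensation of 1,3,5-triketones with primary amines to 4-pyridones (and the N-cyclisation of oximes onto ketones), but an O-alkyl oxime has not served as the built-in nitrogen partner; no stereocentre is formed and C5 and C8 are not touched.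

**Compound list**

1 | cyclopent-2-en-1-one | O=C1CCC=C1 | starting material
2 | oct-1-ene | CCCCCCC=C | starting material
3 | chlorobis(cyclopentadienyl)(octyl)zirconium (octylzirconocene chloride) | CCCCCCCC[Zr+2]Cl.c1cc[cH-]c1.c1cc[cH-]c1 | intermediate
4 | (S)-trimethyl[(3-octylcyclopent-1-en-1-yl)oxy]silane | CCCCCCCC[C@H]1CCC(O[Si](C)(C)C)=C1 | intermediate
5 | (1S,4S,5R)-4-octyl-1-(trimethylsilyloxy)bicyclo[3.1.0]hexane (CH2 bridge anti to octyl) | CCCCCCCC[C@H]1CC[C@]2(O[Si](C)(C)C)C[C@H]12 | intermediate
6 | (3S,4S)-3-chloro-4-octylcyclohexan-1-one (trans) | CCCCCCCC[C@H]1CCC(=O)C[C@@H]1Cl | intermediate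
7 | (S)-4-octylcyclohex-2-en-1-one | CCCCCCCC[C@H]1CCC(=O)C=C1 | intermediate
8 | lithium (S)-4-octylcyclohex-1-en-1-olate | [Li+].CCCCCCCC[C@H]1CCC([O-])=CC1 | intermediate
9 | lithium salt of (2E,4S)-2-(hydroxyimino)-4-octylcyclohexan-1-one | [Li+].CCCCCCCC[C@H]1CCC(=O)/C(=N/[O-])C1 | intermediate
10 | (2E,4S)-2-(methoxyimino)-4-octylcyclohexan-1-one | CCCCCCCC[C@H]1CCC(=O)/C(=N/OC)C1 | intermediate
11 | (1R,2E,4S)-2-(methoxyimino)-4-octylcyclohexan-1-ol (OH cis to octyl) | CCCCCCCC[C@H]1CC[C@@H](O)/C(=N/OC)C1 | intermediate
12 | (1E,2R,5S)-2-methoxy-5-octylcyclohexan-1-one O-methyl oxime | CCCCCCCC[C@H]1CC[C@@H](OC)/C(=N/OC)C1 | intermediate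
13 | methyl 2-methoxyacetate | COCC(=O)OC | starting material
14 | lithium methoxy[(3S,6R)-6-methoxy-3-octylcyclohex-1-en-1-yl]azanide (azaenolate of 12) | [Li+].CCCCCCCC[C@H]1CC[C@@H](OC)C([N-]OC)=C1 | intermediate
15 | 2-methoxy-1-[(1R,2E,3R,6S)-3-methoxy-2-(methoxyimino)-6-octylcyclohexyl]ethan-1-one | CCCCCCCC[C@H]1CC[C@@H](OC)/C(=N/OC)[C@@H]1C(=O)COC | intermediate
16 | N-methoxy-N-methylacetamide | CC(=O)N(C)OC | starting material
17 | dilithium salt of 15, deprotonated at the ring CH and at the methoxymethylene | [Li+].[Li+].CCCCCCCC[C@H]1CC[C@@H](OC)C([N-]OC)=C1/C([O-])=C/OC | intermediate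
18 | (2E)-3-hydroxy-2-methoxy-1-[(1R,2E,3R,6S)-3-methoxy-2-(methoxyimino)-6-octylcyclohexyl]but-2-en-1-one (1,3-diketone drawn as its chelated enol) | CCCCCCCC[C@H]1CC[C@@H](OC)/C(=N/OC)[C@@H]1C(=O)/C(OC)=C(/C)O | intermediate
19 | (5S,8R)-1,3,8-trimethoxy-2-methyl-5-octyl-5,6,7,8-tetrahydroquinolin-4(1H)-one (Waltherione K) | CCCCCCCC[C@H]1CC[C@@H](OC)c2c1c(=O)c(OC)c(C)n2OC | target

**Step count**

Total steps: 7. Longest linear sequence: 7 steps (1 and 2 to 19; 13 and 16 are bought).

**The three steps most likely to fail**

Step 7 (the proposed annulation). The second deprotonation may be incomplete. In the acid stage, the water formed may hydrolyse the oxime ether, or the enamine tautomer may form toward C8 and erode that centre. The fallback uses known chemistry only and brings nitrogen in at the end by pyranone exchange; it sets out from 12 and returns at 19. Hydrolytic oxime-ether cleavage of 12 (aq. HCl, levulinic acid) gives (2R,5S)-2-methoxy-5-octylcyclohexan-1-one F1. Kinetic enolisation on the CH2 side (LiN(CHMe2)2, −78 °C) and acylation with 13 give (2R,5S,6S)-2-methoxy-6-(2-methoxyacetyl)-5-octylcyclohexan-1-one F2. Dianion γ-acetylation with 16 gives the triketone (2E)-3-hydroxy-2-methoxy-1-[(1R,3R,6S)-3-methoxy-6-octyl-2-oxocyclohexyl]but-2-en-1-one F3. Acid cyclodehydration (CF3CO2H) gives (5S,8R)-3,8-dimethoxy-2-methyl-5-octyl-5,6,7,8-tetrahydro-4H-chromen-4-one F4. Exchange with hydroxylamine (NH2OH·HCl, NaOAc, aq. EtOH, reflux) gives (5S,8R)-1-hydroxy-3,8-dimethoxy-2-methyl-5-octyl-5,6,7,8-tetrahydroquinolin-4(1H)-one F5, and MeI with K2CO3 methylates the N–OH to give 19.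

Step 1 (enantioselectivity on the five-membered enone and the one-flask cyclopropanation in the presence of zirconium residues). The fallback moves to the zinc series, where the conjugate addition, silylation and cyclopropanation cascade has precedent; it sets out from 1 and 2 and returns at 5. Hydroboration of 2 (BH3·SMe2) gives trioctylborane F6, and boron–zinc exchange with Et2Zn gives dioctylzinc F7. Addition of F7 to 1 catalysed by Cu(OTf)2 and the phosphoramidite, then Me3SiOTf and CH2I2 in the same flask, give 5.

Step 3 (one-flask reduction, nitrosation and methylation; the borane may interfere and some N-methylation may occur). The fallback isolates the enolate equivalent and the oxime; it sets out from 7 and returns at 10. Conjugate hydrosilylation of 7 (Et3SiH, RhCl(PPh3)3) gives (S)-triethyl[(4-octylcyclohex-1-en-1-yl)oxy]silane F8. Nitrosyl chloride (CH2Cl2, −20 °C) converts it to (2E,4S)-2-(hydroxyimino)-4-octylcyclohexan-1-one F9, and Ag2O with MeI methylates the oxime oxygen to give 10.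

**Further compounds**

F1 | step 7 | (2R,5S)-2-methoxy-5-octylcyclohexan-1-one | CCCCCCCC[C@H]1CC[C@@H](OC)C(=O)C1
F2 | step 7 | (2R,5S,6S)-2-methoxy-6-(2-methoxyacetyl)-5-octylcyclohexan-1-one | CCCCCCCC[C@H]1CC[C@@H](OC)C(=O)[C@@H]1C(=O)COC
F3 | step 7 | (2E)-3-hydroxy-2-methoxy-1-[(1R,3R,6S)-3-methoxy-6-octyl-2-oxocyclohexyl]but-2-en-1-one | CCCCCCCC[C@H]1CC[C@@H](OC)C(=O)[C@@H]1C(=O)/C(OC)=C(/C)O
F4 | step 7 | (5S,8R)-3,8-dimethoxy-2-methyl-5-octyl-5,6,7,8-tetrahydro-4H-chromen-4-one | CCCCCCCC[C@H]1CC[C@@H](OC)c2c1c(=O)c(OC)c(C)o2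
F5 | step 7 | (5S,8R)-1-hydroxy-3,8-dimethoxy-2-methyl-5-octyl-5,6,7,8-tetrahydroquinolin-4(1H)-one | CCCCCCCC[C@H]1CC[C@@H](OC)c2c1c(=O)c(OC)c(C)n2O
F6 | step 1 | trioctylborane | CCCCCCCCB(CCCCCCCC)CCCCCCCC
F7 | step 1 | dioctylzinc | CCCCCCCC[Zn]CCCCCCCC
F8 | step 3 | (S)-triethyl[(4-octylcyclohex-1-en-1-yl)oxy]silane | CCCCCCCC[C@H]1CCC(O[Si](CC)(CC)CC)=CC1
F9 | step 3 | (2E,4S)-2-(hydroxyimino)-4-octylcyclohexan-1-one | CCCCCCCC[C@H]1CCC(=O)/C(=N/O)C1
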